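(The constants are those of an exercise, and the outcome is calculated.)

Start from 240, the binding constant of the idle adduct times the electrophile at the start: it is far above one, so a freed leaving group does not stay free.

    electrophile + nucleophile → acid + target + leaving group (k1 = 8.6 L mol⁻¹ s⁻¹)
    protonated nucleophile ⇌ nucleophile + acid, settled at all times (K2 = 4.0 × 10⁻¹⁰ M)
    buffer acid ⇌ buffer base + acid, settled at all times (K3 = 6.3 × 10⁻⁷ M)
    electrophile + leaving group ⇌ idle adduct, settled at all times (K4 = 12000 L mol⁻¹)
    scavenger + leaving group → scavenged by-product (k5 = 7.0 L mol⁻¹ s⁻¹)
    nucleophile + target → over-reaction product (k6 = 1.4 L mol⁻¹ s⁻¹)

electrophile 20 mM; nucleophile 22.0 mM; buffer base 20.0 mM; buffer acid 2.00 mM; scavenger 20.0 mM; time 15 s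

1. part of the electrophile that has reacted at 15 s
2. pH of the solution at 15 s

- acid is the free proton; pH is minus the decimal logarithm of its molar concentration
- amounts and yields of leaving group count idle adduct too
- what has gone from electrophile into another species counts as reacted, even if it can come back
- run time (flask): 15 s

1. Place the protons first. The buffer acid is a far stronger acid than the protonated nucleophile, so its 2.00 mM go to the nucleophile at once. That leaves a usable c(nucleophile) of 20.0 mM, level with the 20 mM of electrophile. Take these equal partners as the symmetric zero of the scale.

2. Take the lower extreme: each turnover costs one electrophile and one nucleophile. Let x be rate constant times time times usable c(nucleophile), here 2.58. Equal partners in second-order decay then react to the part x/(one + x), which is 72.1%.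

3. Take the upper extreme: each turnover costs two of each. The freed proton takes a second nucleophile, because the buffer base is the much weaker base, and the leaving group takes a second electrophile, because binding is strong. Doubling the cost doubles x. Call twice x the toll clock: 5.16. The reacted part becomes 83.8%.

4. Commit to just under 83.8%. Both tolls are steeply favoured, so I place this flask near the top. The over-reaction spends nucleophile without a turnover, but the half-life of target by that step alone, the other concentrations as charged, is 23 s, longer than the 3.7 s of electrophile by the main step alone.

5. Read the forecast: 80% (77% to 83%) and pH 8.8 (8.65 to 8.95), since each turnover “uses up a second nucleophile through proton capture”. Its 80% lies below my 83.8%.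

The flask gives 81.2% at pH 8.82, inside both forecast ranges. At 15.0 s the idle adduct holds 39.7% of the charged electrophile, while target and over-reaction product together hold 41.6%. Read back through the same law, 81.2% is a clock of 4.32 against the 5.16 reckoned.

Now take the neighbour flask with 12 mM of electrophile, the limiting reagent. Its clock stays 5.16. With r = 0.600 and E = exp(−clock(one − r)) = 0.127, the reacted part (one − E)/(one − rE) is 94.5%. The neighbour flask computes to 90.7%, again below the clock's figure.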